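**Retrosynthetic overview**

1. The target is a flavone unit (benzo ring A, pyranone ring C, 4-methoxyphenyl ring B) bonded from its C3 to C6 of a (2R)-flavanone unit (benzo ring D, dihydropyranone ring E, 4-hydroxyphenyl ring F); the last step is hydrogenolysis of four benzyl ethers.
2. Ring E is closed last by making its C3–C2 bond in an enantioselective, acid-catalysed Petasis–Ferrier-type [1,3] O-to-C rearrangement of a 2-aryl-4-methylidene-4H-1,3-benzodioxine, a temporary ring in which O1–C2 already exists and the future C4 oxygen holds C2 as an acetal.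
3. Enabling feature: O1 and C4 sit ortho on ring D, so the two oxygens can share C2 as an acetal; C2 is flanked by O1 and the para-oxygenated ring F, so it ionises to an aryloxocarbenium ion while C3 of the C4 enol stays tethered through ring D at ring-closing distance.
4. The biaryl bond (flavone C3 to C6 of ring D) is made before that by Negishi coupling of the C3-zincated flavone with the 6-iodo enol acetal; iodine is placed ortho to the chelated 5-OH and the dioxinone fixes which oxygen is O1, so the 6-linkage (not 8) is built in.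
5. Order of rings: A/B/C (apigenin) and D (2,4,6-trihydroxybenzoic acid) are bought; temporary 1,3-dioxinone ring (step 3); methylenation; biaryl; ring E with the C2 stereocentre (step 9).

Key step: step 9

Assumption 1: the sense of induction of the chiral acid in step 9 cannot be predicted with certainty; the (S,S) catalyst is written, and its mirror image would be used if it favoured the (2S) series.
Assumption 2: the biaryl axis between flavone C3 and C6 of ring D is not defined in the target and is left uncontrolled; compounds 7–12 and 15 are racemic at the acetal carbon, a centre that step 9 erases.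

**Route**

Step 1
Reactants: 1 apigenin
Product: 2 5-hydroxy-7-methoxy-2-(4-methoxyphenyl)-4H-chromen-4-one
Conditions: Me2SO4 (2.1 equiv), K2CO3, acetone, reflux
Reagents that add atoms: dimethyl sulfate, COS(=O)(=O)OC
Why: Williamson O-methylation; the 5-OH, hydrogen-bonded to the C4 carbonyl, should stay free while the more acidic 7- and 4'-OH are alkylated.

Step 2
Reactants: 2 5-hydroxy-7-methoxy-2-(4-methoxyphenyl)-4H-chromen-4-one
Product: 3 5-(benzyloxy)-7-methoxy-2-(4-methoxyphenyl)-4H-chromen-4-one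
Conditions: BnBr, K2CO3, KI (cat.), DMF, 70 °C
Reagents that add atoms: benzyl bromide, BrCc1ccccc1
Why: Williamson O-benzylation of the chelated 5-OH under forcing conditions should mask the only acidic proton before C3 metalation with a group that hydrogenolysis removes.

Step 3
Reactants: 4 2,4,6-trihydroxybenzoic acid; 5 4-(benzyloxy)benzaldehyde
Product: 8 2-[4-(benzyloxy)phenyl]-5,7-dihydroxy-4H-1,3-benzodioxin-4-one, via tetrakis-TMS benzoate 6 (not isolated), via bis-TMS benzodioxinone 7 (not isolated)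
Conditions: (Me3Si)2NH, Me3SiCl (cat.), THF, reflux, evaporate; then 5, Me3SiOSO2CF3 (10 mol%), CH2Cl2, −78 °C; aq. citric acid/THF, 0 °C
Reagents that add atoms: none
Why: Silyl-triflate-catalysed acetalisation of a bis-silylated hydroxy acid with an aldehyde (the union step of the Petasis–Ferrier sequence) should give the six-membered acylal at −78 °C, forming O1–C2 at one of the two equivalent ortho oxygens of ring D.

Step 4
Reactants: 8 2-[4-(benzyloxy)phenyl]-5,7-dihydroxy-4H-1,3-benzodioxin-4-one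
Product: 9 7-(benzyloxy)-2-[4-(benzyloxy)phenyl]-5-hydroxy-4H-1,3-benzodioxin-4-one
Conditions: BnBr (1.05 equiv), K2CO3, acetone, rt
Reagents that add atoms: benzyl bromide, BrCc1ccccc1
Why: Williamson etherification should be selective for the 7-OH because the 5-OH is chelated to the lactone carbonyl.

Step 5
Reactants: 9 7-(benzyloxy)-2-[4-(benzyloxy)phenyl]-5-hydroxy-4H-1,3-benzodioxin-4-one
Product: 10 7-(benzyloxy)-2-[4-(benzyloxy)phenyl]-5-hydroxy-6-iodo-4H-1,3-benzodioxin-4-one
Conditions: BnMe3N+ ICl2− (1.05 equiv), CaCO3, CH2Cl2/MeOH, rt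
Reagents that add atoms: benzyltrimethylammonium dichloroiodate, C[N+](C)(C)Cc1ccccc1.Cl[I-]Cl
Why: Electrophilic aromatic iodination directed ortho to the chelated phenol, the pattern known for 5-hydroxy-7-alkoxy chromone-type rings, should place iodine at C6 between the two oxygens, the other aryl rings being far less activated.

Step 6
Reactants: 10 7-(benzyloxy)-2-[4-(benzyloxy)phenyl]-5-hydroxy-6-iodo-4H-1,3-benzodioxin-4-one
Product: 11 5,7-bis(benzyloxy)-2-[4-(benzyloxy)phenyl]-6-iodo-4H-1,3-benzodioxin-4-one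
Conditions: BnBr, Cs2CO3, DMF, 40 °C
Reagents that add atoms: benzyl bromide, BrCc1ccccc1
Why: Williamson benzylation of the hindered, chelated 5-OH removes the last acidic proton before the organozinc coupling and the acid-catalysed key step.

Step 7
Reactants: 11 5,7-bis(benzyloxy)-2-[4-(benzyloxy)phenyl]-6-iodo-4H-1,3-benzodioxin-4-one
Product: 12 5,7-bis(benzyloxy)-2-[4-(benzyloxy)phenyl]-6-iodo-4-methylidene-4H-1,3-benzodioxine
Conditions: Cp2TiMe2 (dimethyltitanocene, 2.5 equiv), toluene/THF, 70 °C, dark; filtration through basic Al2O3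
Reagents that add atoms: dimethyltitanocene, [CH3-].[CH3-].[Ti+4].c1cc[cH-]c1.c1cc[cH-]c1
Why: Petasis methylenation (titanium methylidene, [2+2]/retro-[2+2]) should turn the acylal C=O into the exocyclic enol ether without a tetrahedral intermediate that could eject the acetal, as with 1,3-dioxan-4-ones, leaving aryl iodide and benzyl ethers untouched.

Step 8
Reactants: 3 5-(benzyloxy)-7-methoxy-2-(4-methoxyphenyl)-4H-chromen-4-one; 12 5,7-bis(benzyloxy)-2-[4-(benzyloxy)phenyl]-6-iodo-4-methylidene-4H-1,3-benzodioxine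
Product: 15 5-(benzyloxy)-3-{5,7-bis(benzyloxy)-2-[4-(benzyloxy)phenyl]-4-methylidene-4H-1,3-benzodioxin-6-yl}-7-methoxy-2-(4-methoxyphenyl)-4H-chromen-4-one, via 3-lithioflavone 13 (not isolated), via flavon-3-ylzinc chloride 14 (not isolated)
Conditions: 3, LiN(i-Pr)2, THF, −78 °C; ZnCl2, −78 °C → rt; then 12, Pd2(dba)3 (2.5 mol%), SPhos (10 mol%), THF, 55 °C
Reagents that add atoms: none
Why: Directed C3-lithiation of the flavone (C2 blocked), transmetalation to zinc and Negishi cross-coupling on a dialkylbiarylphosphine-ligated zerovalent palladium catalyst should tolerate the di-ortho-substituted partners under conditions free of acid and strong base, so the enol acetal survives.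

Step 9
Reactants: 15 5-(benzyloxy)-3-{5,7-bis(benzyloxy)-2-[4-(benzyloxy)phenyl]-4-methylidene-4H-1,3-benzodioxin-6-yl}-7-methoxy-2-(4-methoxyphenyl)-4H-chromen-4-one
Product: 16 (2R)-5,7-bis(benzyloxy)-2-[4-(benzyloxy)phenyl]-6-[5-(benzyloxy)-7-methoxy-2-(4-methoxyphenyl)-4-oxo-4H-chromen-3-yl]-2,3-dihydro-4H-chromen-4-one
Conditions: (S,S)-IDPi chiral Brønsted acid (BINOL-derived imidodiphosphorimidate, 5 mol%), 4 Å MS, toluene/CH2Cl2, −60 → −20 °C; Et3N quench
Reagents that add atoms: none
Why: Proposed new method: the chiral acid protonates the exocyclic enol ether of 15 (at C3 or at O3), the C2–O3 bond of the acetal ionises to an aryloxocarbenium ion O1=C2 stabilised by the 4-benzyloxyphenyl ring F, and C3 of the enol of the C4 ketone, its own leaving group and still tethered through ring D, attacks C2 to give the chroman-4-one and return the proton. The closest known reaction types are the Lewis-acid Petasis–Ferrier rearrangement of 4-methylidene-1,3-dioxanes to tetrahydropyran-4-ones and the chiral-phosphoric-acid-catalysed Petasis–Ferrier-type rearrangements of cyclic vinyl acetals and hemiaminal vinyl ethers, where the same kind of ion pair recombines at carbon under control of the chiral anion. Ring E closes in a 6-(enolendo)-endo-trig mode (C3 onto the O1=C2 oxocarbenium), a net [1,3] O-to-C shift that also unveils the C4 ketone. The C2 stereocentre is controlled by the catalyst alone: the acetal centre of racemic 15 is erased on ionisation, and the confined chiral anion, ion-paired with the oxocarbenium and hydrogen-bonded to the enol OH, should select the face of C2 that leads to (2R). The step needs C2–O3 rather than C2–O1 cleavage and no crossover: C-protonation of the electron-rich styrene-type enol ether leads only to C2–O3 cleavage and any O1 cleavage is reversible, every other phenol is benzylated so the aldehyde carbon cannot move to another oxygen (which keeps the 6-linkage), and low temperature with molecular sieves suppresses hydrolysis and intermolecular aldol paths.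

Step 10
Reactants: 16 (2R)-5,7-bis(benzyloxy)-2-[4-(benzyloxy)phenyl]-6-[5-(benzyloxy)-7-methoxy-2-(4-methoxyphenyl)-4-oxo-4H-chromen-3-yl]-2,3-dihydro-4H-chromen-4-one
Product: 17 (2R)-5,7-dihydroxy-6-[5-hydroxy-7-methoxy-2-(4-methoxyphenyl)-4-oxo-4H-chromen-3-yl]-2-(4-hydroxyphenyl)-2,3-dihydro-4H-chromen-4-one (CNP0292254.1)
Conditions: H2 (1 atm), Pd/C (10 wt% Pd on carbon), EtOAc/THF, rt
Reagents that add atoms: none
Why: Hydrogenolysis of the four aryl benzyl ethers under neutral conditions should leave the tetrasubstituted flavone C2=C3, the aryl ketone and the C2 stereocentre untouched, since no base is present to open ring E by retro-oxa-Michael reaction.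

**Compound list**

1 | apigenin, 5,7-dihydroxy-2-(4-hydroxyphenyl)-4H-chromen-4-one | O=c1cc(-c2ccc(O)cc2)oc2cc(O)cc(O)c12 | starting material
2 | 5-hydroxy-7-methoxy-2-(4-methoxyphenyl)-4H-chromen-4-one | COc1ccc(-c2cc(=O)c3c(O)cc(OC)cc3o2)cc1 | intermediate
3 | 5-(benzyloxy)-7-methoxy-2-(4-methoxyphenyl)-4H-chromen-4-one | COc1ccc(-c2cc(=O)c3c(OCc4ccccc4)cc(OC)cc3o2)cc1 | intermediate
4 | 2,4,6-trihydroxybenzoic acid | OC(=O)c1c(O)cc(O)cc1O | starting material
5 | 4-(benzyloxy)benzaldehyde | O=Cc1ccc(OCc2ccccc2)cc1 | starting material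
6 | trimethylsilyl 2,4,6-tris(trimethylsilyloxy)benzoate | C[Si](C)(C)OC(=O)c1c(O[Si](C)(C)C)cc(O[Si](C)(C)C)cc1O[Si](C)(C)C | intermediate
7 | 2-[4-(benzyloxy)phenyl]-5,7-bis(trimethylsilyloxy)-4H-1,3-benzodioxin-4-one (racemic) | O=C1OC(c2ccc(OCc3ccccc3)cc2)Oc2cc(O[Si](C)(C)C)cc(O[Si](C)(C)C)c21 | intermediate
8 | 2-[4-(benzyloxy)phenyl]-5,7-dihydroxy-4H-1,3-benzodioxin-4-one (racemic) | O=C1OC(c2ccc(OCc3ccccc3)cc2)Oc2cc(O)cc(O)c21 | intermediate
9 | 7-(benzyloxy)-2-[4-(benzyloxy)phenyl]-5-hydroxy-4H-1,3-benzodioxin-4-one (racemic) | O=C1OC(c2ccc(OCc3ccccc3)cc2)Oc2cc(OCc3ccccc3)cc(O)c21 | intermediate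
10 | 7-(benzyloxy)-2-[4-(benzyloxy)phenyl]-5-hydroxy-6-iodo-4H-1,3-benzodioxin-4-one (racemic) | O=C1OC(c2ccc(OCc3ccccc3)cc2)Oc2cc(OCc3ccccc3)c(I)c(O)c21 | intermediate
11 | 5,7-bis(benzyloxy)-2-[4-(benzyloxy)phenyl]-6-iodo-4H-1,3-benzodioxin-4-one (racemic) | O=C1OC(c2ccc(OCc3ccccc3)cc2)Oc2cc(OCc3ccccc3)c(I)c(OCc3ccccc3)c21 | intermediate
12 | 5,7-bis(benzyloxy)-2-[4-(benzyloxy)phenyl]-6-iodo-4-methylidene-4H-1,3-benzodioxine (racemic) | C=C1OC(c2ccc(OCc3ccccc3)cc2)Oc2cc(OCc3ccccc3)c(I)c(OCc3ccccc3)c21 | intermediate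
13 | [5-(benzyloxy)-7-methoxy-2-(4-methoxyphenyl)-4-oxo-4H-chromen-3-yl]lithium | COc1ccc(-c2oc3cc(OC)cc(OCc4ccccc4)c3c(=O)c2[Li])cc1 | intermediate
14 | [5-(benzyloxy)-7-methoxy-2-(4-methoxyphenyl)-4-oxo-4H-chromen-3-yl]zinc chloride | COc1ccc(-c2oc3cc(OC)cc(OCc4ccccc4)c3c(=O)c2[Zn]Cl)cc1 | intermediate
15 | 5-(benzyloxy)-3-{5,7-bis(benzyloxy)-2-[4-(benzyloxy)phenyl]-4-methylidene-4H-1,3-benzodioxin-6-yl}-7-methoxy-2-(4-methoxyphenyl)-4H-chromen-4-one (racemic at the acetal carbon) | C=C1OC(c2ccc(OCc3ccccc3)cc2)Oc2cc(OCc3ccccc3)c(-c3c(-c4ccc(OC)cc4)oc4cc(OC)cc(OCc5ccccc5)c4c3=O)c(OCc3ccccc3)c21 | intermediate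
16 | (2R)-5,7-bis(benzyloxy)-2-[4-(benzyloxy)phenyl]-6-[5-(benzyloxy)-7-methoxy-2-(4-methoxyphenyl)-4-oxo-4H-chromen-3-yl]-2,3-dihydro-4H-chromen-4-one | COc1ccc(-c2oc3cc(OC)cc(OCc4ccccc4)c3c(=O)c2-c2c(OCc3ccccc3)cc3c(c2OCc2ccccc2)C(=O)C[C@H](c2ccc(OCc4ccccc4)cc2)O3)cc1 | intermediate
17 | (2R)-5,7-dihydroxy-6-[5-hydroxy-7-methoxy-2-(4-methoxyphenyl)-4-oxo-4H-chromen-3-yl]-2-(4-hydroxyphenyl)-2,3-dihydro-4H-chromen-4-one | COc1ccc(-c2oc3cc(OC)cc(O)c3c(=O)c2-c2c(O)cc3c(c2O)C(=O)C[C@H](c2ccc(O)cc2)O3)cc1 | target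

**Step count and risks**

Total step count: 10. Longest linear sequence: 8 steps (steps 3 to 10, from 2,4,6-trihydroxybenzoic acid); the flavone branch (steps 1 and 2) joins at step 8.

Steps most likely to fail:

Step 9 (bears the proposed method). The recombination of the ion pair may show poor facial selectivity; adventitious water may split off the aldehyde carbon, followed by unselective aldol and oxa-Michael re-condensation; the basic flavone carbonyl may sequester the acid; and acid-catalysed opening and re-closure of ring E may erode the C2 configuration. The fallback uses known chemistry, sets out from 15 and comes back at 16. Compound 15 is treated with Me2AlCl in CH2Cl2 at −78 → 0 °C, the established Lewis-acid Petasis–Ferrier rearrangement through an aluminium enolate and the oxocarbenium ion. This should give the racemic protected flavanone F1. Preparative HPLC on an amylose tris(3,5-dimethylphenylcarbamate) phase would then separate 16 from the (2S)-configured protected flavanone F2.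

Step 8. Transmetalation and reductive elimination may be slow at a biaryl bond with four ortho substituents, the 3-metalated flavone may ring-open on warming, and zinc salts may trigger premature rearrangement of the enol acetal. The fallback reverses the roles of the partners and works in basic medium; it sets out from 3 and 12 and comes back at 15. Flavone 3 is lithiated as in step 8 (13) and quenched with I2 to give 5-(benzyloxy)-3-iodo-7-methoxy-2-(4-methoxyphenyl)-4H-chromen-4-one F3. Iodide 12 is borylated with bis(pinacolato)diboron, PdCl2(dppf) and KOAc in dioxane at 80 °C to give the pinacol boronate of the enol acetal F4. Suzuki–Miyaura coupling of F3 with F4 (Pd(OAc)2, SPhos, K3PO4, toluene/H2O, 80 °C) should then give 15.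

Step 3. Friedel–Crafts hydroxyalkylation of the electron-rich ring D by the activated aldehyde and decarboxylation of the acid may compete with acetal formation. The fallback decorates ring D on a robust acetonide first and attaches the aldehyde last, when only one phenol is free and the ring is deactivated; it sets out from 4 and comes back at 11, so steps 3 to 6 are replaced.
- Acid 4 with acetone, (CF3CO)2O and CF3CO2H gives 5,7-dihydroxy-2,2-dimethyl-4H-1,3-benzodioxin-4-one F5.
- BnBr and K2CO3 give 7-(benzyloxy)-5-hydroxy-2,2-dimethyl-4H-1,3-benzodioxin-4-one F6.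
- Benzyltrimethylammonium dichloroiodate and CaCO3 give 7-(benzyloxy)-5-hydroxy-6-iodo-2,2-dimethyl-4H-1,3-benzodioxin-4-one F7.
- BnBr and Cs2CO3 give 5,7-bis(benzyloxy)-6-iodo-2,2-dimethyl-4H-1,3-benzodioxin-4-one F8.
- KOH in THF/H2O, then cold acidification, gives 2,4-bis(benzyloxy)-6-hydroxy-3-iodobenzoic acid F9.
- Silylation with (Me3Si)2NH gives trimethylsilyl 2,4-bis(benzyloxy)-3-iodo-6-(trimethylsilyloxy)benzoate F10, which with aldehyde 5 and Me3SiOSO2CF3 (cat.) at −78 °C should give 11.

**Further compounds**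

F1 | step 9 | racemic 5,7-bis(benzyloxy)-2-[4-(benzyloxy)phenyl]-6-[5-(benzyloxy)-7-methoxy-2-(4-methoxyphenyl)-4-oxo-4H-chromen-3-yl]-2,3-dihydro-4H-chromen-4-one | COc1ccc(-c2oc3cc(OC)cc(OCc4ccccc4)c3c(=O)c2-c2c(OCc3ccccc3)cc3c(c2OCc2ccccc2)C(=O)CC(c2ccc(OCc4ccccc4)cc2)O3)cc1
F2 | step 9 | (2S)-5,7-bis(benzyloxy)-2-[4-(benzyloxy)phenyl]-6-[5-(benzyloxy)-7-methoxy-2-(4-methoxyphenyl)-4-oxo-4H-chromen-3-yl]-2,3-dihydro-4H-chromen-4-one | COc1ccc(-c2oc3cc(OC)cc(OCc4ccccc4)c3c(=O)c2-c2c(OCc3ccccc3)cc3c(c2OCc2ccccc2)C(=O)C[C@@H](c2ccc(OCc4ccccc4)cc2)O3)cc1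
F3 | step 8 | 5-(benzyloxy)-3-iodo-7-methoxy-2-(4-methoxyphenyl)-4H-chromen-4-one | COc1ccc(-c2oc3cc(OC)cc(OCc4ccccc4)c3c(=O)c2I)cc1
F4 | step 8 | 2-{5,7-bis(benzyloxy)-2-[4-(benzyloxy)phenyl]-4-methylidene-4H-1,3-benzodioxin-6-yl}-4,4,5,5-tetramethyl-1,3,2-dioxaborolane | C=C1OC(c2ccc(OCc3ccccc3)cc2)Oc2cc(OCc3ccccc3)c(B3OC(C)(C)C(C)(C)O3)c(OCc3ccccc3)c21
F5 | step 3 | 5,7-dihydroxy-2,2-dimethyl-4H-1,3-benzodioxin-4-one | CC1(C)OC(=O)c2c(O)cc(O)cc2O1
F6 | step 3 | 7-(benzyloxy)-5-hydroxy-2,2-dimethyl-4H-1,3-benzodioxin-4-one | CC1(C)OC(=O)c2c(O)cc(OCc3ccccc3)cc2O1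
F7 | step 3 | 7-(benzyloxy)-5-hydroxy-6-iodo-2,2-dimethyl-4H-1,3-benzodioxin-4-one | CC1(C)OC(=O)c2c(O)c(I)c(OCc3ccccc3)cc2O1
F8 | step 3 | 5,7-bis(benzyloxy)-6-iodo-2,2-dimethyl-4H-1,3-benzodioxin-4-one | CC1(C)OC(=O)c2c(OCc3ccccc3)c(I)c(OCc3ccccc3)cc2O1
F9 | step 3 | 2,4-bis(benzyloxy)-6-hydroxy-3-iodobenzoic acid | OC(=O)c1c(O)cc(OCc2ccccc2)c(I)c1OCc1ccccc1
F10 | step 3 | trimethylsilyl 2,4-bis(benzyloxy)-3-iodo-6-(trimethylsilyloxy)benzoate | C[Si](C)(C)OC(=O)c1c(O[Si](C)(C)C)cc(OCc2ccccc2)c(I)c1OCc1ccccc1
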